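## Retrosynthetic overview

1. Target 24 ⇐ bis(chloroacetate) 23: both chloroacetates are removed at the end and the C19 acetate is kept.
2. 23 ⇐ ring-A methylenecyclohexane 13 (C6=C5) + (E)-allylic chloride 18 (C7–C9 plus side chain). C6–C7 and C9–C10 form in one cationic (3+3) annulation that closes ring B, the only ring made; ring A is bought as ketoisophorone.
3. Enabling feature: ring B is a 2-methylcyclohexene. Its C7=C8(C17)–C9 unit is a 2-methylallyl fragment (the oxidised (E)-methyl end of a geranyl chain). C10 (quaternary, C20) sits next to C5–H, which is the 1,2-hydride-shift isomer of the cation formed at C5 of a 2-methylenecyclohexane carrying H on C10.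
4. 13 ⇐ ketoisophorone 1: asymmetric transfer hydrogenation (C2), oxime-directed C–H acetoxylation of the C4 methyl cis to the C2 oxygen (C19), methylenation (C6), Mitsunobu inversion at C2.
5. 18 ⇐ geraniol 14: chloroacetylation, allylic oxidation of the (E)-methyl group (C7), chlorination.

Key step: step 13

Remark on the chemistry: labdane numbering is used throughout (ring A = C1–C5, C10; ring B = C5–C10; C17 on C8; C18/C19 on C4 with C19 = CH2OAc cis to C20; C20 on C10). α is the face of H-5, β the face of C20. The target is read as (2R,4S,5R,9S,10R,13E).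

## Route

Step 1
Reactants: 1 ketoisophorone (2,6,6-trimethylcyclohex-2-ene-1,4-dione)
Product: 2 (R)-4-hydroxy-2,6,6-trimethylcyclohex-2-en-1-one
Conditions: RuCl(p-cymene)[(R,R)-TsDPEN] (0.5 mol%), HCO2H/Et3N 5:2, CH2Cl2, rt
Reagents that add atoms: none
Why: Noyori asymmetric transfer hydrogenation should reduce only the unhindered C4 carbonyl (C1 is flanked by the gem-dimethyl carbon and the methyl-bearing alkene carbon), and the catalyst is expected to read the enone π-system like an aryl group so that the (R,R)-ligand gives the (R)-carbinol (future C2, oxygen β), the enantiomeric ligand being the remedy if the sense is opposite.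

Step 2
Reactants: 2 (R)-4-hydroxy-2,6,6-trimethylcyclohex-2-en-1-one
Product: 3 (R)-4-[(tert-butyldiphenylsilyl)oxy]-2,6,6-trimethylcyclohex-2-en-1-one
Conditions: TBDPSCl, imidazole, DMF, rt
Reagents that add atoms: tert-butyl(chloro)diphenylsilane CC(C)(C)[Si](Cl)(c1ccccc1)c1ccccc1
Why: Standard silylation of a secondary alcohol, which also removes the risk of isomerising the γ-hydroxy enone to the 1,4-dione in the next step.

Step 3
Reactants: 3 (R)-4-[(tert-butyldiphenylsilyl)oxy]-2,6,6-trimethylcyclohex-2-en-1-one
Product: 4 (4S,6R)-4-[(tert-butyldiphenylsilyl)oxy]-2,2,6-trimethylcyclohexan-1-one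
Conditions: H2 (1 atm), 5% Pd/C, EtOAc, rt; then DBU (0.2 equiv), CH2Cl2, rt
Reagents that add atoms: none
Why: Catalytic hydrogenation of the electron-poor enone C=C followed by base equilibration of the new α-stereocentre should give the cis isomer, in which the C6 methyl and the silyloxy group are both equatorial (thermodynamic control).

Step 4
Reactants: 4 (4S,6R)-4-[(tert-butyldiphenylsilyl)oxy]-2,2,6-trimethylcyclohexan-1-one
Product: 5 (1E,4S,6R)-4-[(tert-butyldiphenylsilyl)oxy]-2,2,6-trimethylcyclohexan-1-one oxime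
Conditions: NH2OH·HCl, pyridine, EtOH, 80 °C
Reagents that add atoms: hydroxylamine hydrochloride Cl.NO
Why: Oxime condensation of a hindered ketone under forcing conditions should place the hydroxyl group syn to the tertiary α-carbon and away from the quaternary one, so that the nitrogen lone pair points at the gem-dimethyl carbon.

Step 5
Reactants: 5 (1E,4S,6R)-4-[(tert-butyldiphenylsilyl)oxy]-2,2,6-trimethylcyclohexan-1-one oxime
Product: 7 (1E,2S,4S,6R)-2-(acetoxymethyl)-4-[(tert-butyldiphenylsilyl)oxy]-2,6-dimethylcyclohexan-1-one O-acetyl oxime, via O-acetyl oxime 6 (not isolated)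
Conditions: Pd(OAc)2 (10 mol%), PhI(OAc)2 (1.5 equiv), AcOH/Ac2O 1:1, 90 °C
Reagents that add atoms: acetic anhydride CC(=O)OC(C)=O; (diacetoxyiodo)benzene CC(=O)OI(OC(C)=O)c1ccccc1
Why: Oxime-directed Pd(II)/Pd(IV) β-C(sp3)–H acetoxylation should functionalise the methyl group that lies in the C=N plane, that is the equatorial one, which is cis to the equatorial silyloxy group because the flipped chair would be triaxial, so the new quaternary centre (C4, acetoxymethyl β) is set by the carbinol centre from step 1.

Step 6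
Reactants: 7 (1E,2S,4S,6R)-2-(acetoxymethyl)-4-[(tert-butyldiphenylsilyl)oxy]-2,6-dimethylcyclohexan-1-one O-acetyl oxime
Product: 9 (2R,4S,6R)-2-(acetoxymethyl)-4-[(tert-butyldiphenylsilyl)oxy]-2,6-dimethylcyclohexan-1-one, via N-H ketimine 8 (not isolated)
Conditions: TiCl3 (aq., 4 equiv), NH4OAc, THF/H2O, 0 °C → rt; then DBU (0.2 equiv), CH2Cl2, rt
Reagents that add atoms: water O
Why: Ti(III) reductive cleavage of the N–O bond and hydrolysis of the imine should free the ketone without touching the primary acetate, and the base wash returns the α-methyl centre to the all-equatorial isomer (methyl β, H α), which has no β-elimination path because the acetoxymethyl carbon is quaternary.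

Step 7
Reactants: 9 (2R,4S,6R)-2-(acetoxymethyl)-4-[(tert-butyldiphenylsilyl)oxy]-2,6-dimethylcyclohexan-1-one
Product: 10 [(1S,3R,5S)-5-[(tert-butyldiphenylsilyl)oxy]-1,3-dimethyl-2-methylidenecyclohexyl]methyl acetate
Conditions: Zn, CH2Br2, TiCl4, THF/CH2Cl2, 0 °C → rt
Reagents that add atoms: dibromomethane BrCBr
Why: Takai–Lombardo methylenation converts hindered, enolisable ketones under non-basic conditions, so the acetate survives and the α-stereocentre (future C10, H α) is frozen.

Step 8
Reactants: 10 [(1S,3R,5S)-5-[(tert-butyldiphenylsilyl)oxy]-1,3-dimethyl-2-methylidenecyclohexyl]methyl acetate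
Product: 11 [(1S,3R,5S)-5-hydroxy-1,3-dimethyl-2-methylidenecyclohexyl]methyl acetate
Conditions: TBAF, AcOH, THF, rt → 40 °C
Reagents that add atoms: none
Why: Acetic-acid-buffered fluoride desilylation should free the secondary alcohol without cleaving the neopentyl acetate, which has no neighbouring hydroxyl group to migrate to.

Step 9
Reactants: 11 [(1S,3R,5S)-5-hydroxy-1,3-dimethyl-2-methylidenecyclohexyl]methyl acetate
Product: 13 [(1S,3R,5R)-5-(chloroacetoxy)-1,3-dimethyl-2-methylidenecyclohexyl]methyl acetate, via alkoxyphosphonium ion 12 (not isolated)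
Conditions: ClCH2CO2H, PPh3, DIAD, toluene, 0 °C → rt
Reagents that add atoms: chloroacetic acid OC(=O)CCl
Why: Mitsunobu reaction with the acidic chloroacetic acid, the variant used for hindered secondary alcohols, should invert the carbinol centre by SN2 to the α-oxygen of the target (C2) and install the ester that protects it in the key step.

Step 10
Reactants: 14 geraniol
Product: 15 geranyl chloroacetate
Conditions: ClCH2COCl, pyridine, CH2Cl2, 0 °C
Reagents that add atoms: chloroacetyl chloride ClCC(Cl)=O
Why: Simple acylation of a primary allylic alcohol, giving an ester that deactivates the 2,3-alkene and can later be removed beside an acetate.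

Step 11
Reactants: 15 geranyl chloroacetate
Product: 16 (2E,6E)-8-hydroxy-3,7-dimethylocta-2,6-dien-1-yl chloroacetate
Conditions: SeO2 (0.3 equiv), t-BuOOH (3 equiv), salicylic acid (0.1 equiv), CH2Cl2, rt
Reagents that add atoms: tert-butyl hydroperoxide CC(C)(C)OO; selenium dioxide O=[Se]=O
Why: Riley-type allylic oxidation (ene reaction then [2,3]-shift) should attack the (E)-methyl group of the distal, more electron-rich trisubstituted alkene and keep the E geometry.

Step 12
Reactants: 16 (2E,6E)-8-hydroxy-3,7-dimethylocta-2,6-dien-1-yl chloroacetate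
Product: 18 (2E,6E)-8-chloro-3,7-dimethylocta-2,6-dien-1-yl chloroacetate, via allylic mesylate 17 (not isolated)
Conditions: MsCl, 2,4,6-collidine, LiCl, DMF, 0 °C
Reagents that add atoms: lithium chloride [Li+].[Cl-]
Why: Mesylation and in situ SN2 displacement by chloride converts primary allylic alcohols to chlorides without allylic transposition or loss of alkene geometry, and chloride exchange at the chloroacetate is degenerate.

Step 13
Reactants: 13 [(1S,3R,5R)-5-(chloroacetoxy)-1,3-dimethyl-2-methylidenecyclohexyl]methyl acetate; 18 (2E,6E)-8-chloro-3,7-dimethylocta-2,6-dien-1-yl chloroacetate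
Product: 23 19-acetoxylabda-7,13E-diene-2α,15-diyl bis(chloroacetate), via allyl cation 19 (not isolated), via tertiary C5 cation 20 (not isolated), via tertiary C10 cation 21 (not isolated), via bicyclic C8 cation 22 (not isolated)
Conditions: SnCl4 (5 equiv), 2,6-di-tert-butyl-4-methylpyridine (1.5 equiv), CH2Cl2, −78 → −45 °C, slow addition of 18 (1.3 equiv); Et3N/MeOH quench at −78 °C
Reagents that add atoms: none
Why: Proposed new method: SnCl4 abstracts chloride from 18 to give the (E)-2-methylallyl cation 19, whose CH2 terminus (C7) is attacked by the exocyclic CH2 (C6) of 13 to give tertiary cation 20; a suprafacial 1,2-shift of the axial α-hydrogen from C10 to C5 gives cation 21, which is captured through C9 by the C8=C9 alkene to close ring B (cation 22), and loss of H-7 to the hindered pyridine gives the C7=C8 alkene. The closest known reaction types are the Lewis-acid-promoted addition of allylic chlorides to 1,1-dialkylethylenes (the laboratory counterpart of head-to-tail prenyl transfer) and the cationic cyclisation of monocyclic cyclogeranyl-type trienes to trans-decalins; joining them in one flask as a two-component (3+3) annulation is the new element. Ring B closes in the 6-endo-trig mode with respect to the C8=C9 alkene through a chair transition state. C5 is set by the suprafacial hydride shift (the α-H on C10 of 13 becomes H-5α), C10 by attack of C9 on the cation with the C6 tether equatorial (trans fusion, C20 axial and cis to C19, in the chair that keeps the C2 chloroacetoxy group equatorial), and C9 by the E geometry of C8=C9, which places C11 equatorial. The step needs attack at the primary terminus of 19 (secured by the hindered nucleophile and by formation of the trisubstituted alkene), no participation of the C13=C14 alkene and no ionisation at C15 (secured by the SnCl4-complexed allylic chloroacetate, which also stops the cascade at the bicycle), and proton loss towards C7 rather than C17 or C9 (kinetic, at low temperature with base present, and the least secure point).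

Step 14
Reactants: 23 19-acetoxylabda-7,13E-diene-2α,15-diyl bis(chloroacetate)
Product: 24 2α,15-dihydroxylabda-7,13E-dien-19-yl acetate (target, CNP0319060.1)
Conditions: thiourea (6 equiv), NaHCO3, EtOH, 55 °C
Reagents that add atoms: none
Why: Thiourea displaces the α-chloride and cyclises onto the ester carbonyl (Hantzsch-type formation of pseudothiohydantoin), which should release both alcohols under conditions that leave the hindered neopentyl acetate and both alkenes untouched.

## Compound list

1 | ketoisophorone (2,6,6-trimethylcyclohex-2-ene-1,4-dione) | CC1=CC(=O)CC(C)(C)C1=O | starting material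
2 | (R)-4-hydroxy-2,6,6-trimethylcyclohex-2-en-1-one | CC1(C)C[C@@H](O)C=C(C)C1=O | intermediate
3 | (R)-4-[(tert-butyldiphenylsilyl)oxy]-2,6,6-trimethylcyclohex-2-en-1-one | CC1(C)C[C@@H](O[Si](c2ccccc2)(c2ccccc2)C(C)(C)C)C=C(C)C1=O | intermediate
4 | (4S,6R)-4-[(tert-butyldiphenylsilyl)oxy]-2,2,6-trimethylcyclohexan-1-one | CC1(C)C[C@@H](O[Si](c2ccccc2)(c2ccccc2)C(C)(C)C)C[C@@H](C)C1=O | intermediate
5 | (1E,4S,6R)-4-[(tert-butyldiphenylsilyl)oxy]-2,2,6-trimethylcyclohexan-1-one oxime | CC1(C)C[C@@H](O[Si](c2ccccc2)(c2ccccc2)C(C)(C)C)C[C@@H](C)/C1=N\O | intermediate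
6 | O-acetyl oxime of 5 (not isolated) | CC1(C)C[C@@H](O[Si](c2ccccc2)(c2ccccc2)C(C)(C)C)C[C@@H](C)/C1=N\OC(C)=O | intermediate
7 | (1E,2S,4S,6R)-2-(acetoxymethyl)-4-[(tert-butyldiphenylsilyl)oxy]-2,6-dimethylcyclohexan-1-one O-acetyl oxime | CC(=O)OC[C@@]1(C)C[C@@H](O[Si](c2ccccc2)(c2ccccc2)C(C)(C)C)C[C@@H](C)/C1=N\OC(C)=O | intermediate
8 | N-H ketimine of 9 (not isolated) | CC(=O)OC[C@@]1(C)C[C@@H](O[Si](c2ccccc2)(c2ccccc2)C(C)(C)C)C[C@@H](C)C1=N | intermediate
9 | (2R,4S,6R)-2-(acetoxymethyl)-4-[(tert-butyldiphenylsilyl)oxy]-2,6-dimethylcyclohexan-1-one | CC(=O)OC[C@@]1(C)C[C@@H](O[Si](c2ccccc2)(c2ccccc2)C(C)(C)C)C[C@@H](C)C1=O | intermediate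
10 | [(1S,3R,5S)-5-[(tert-butyldiphenylsilyl)oxy]-1,3-dimethyl-2-methylidenecyclohexyl]methyl acetate | CC(=O)OC[C@@]1(C)C[C@@H](O[Si](c2ccccc2)(c2ccccc2)C(C)(C)C)C[C@@H](C)C1=C | intermediate
11 | [(1S,3R,5S)-5-hydroxy-1,3-dimethyl-2-methylidenecyclohexyl]methyl acetate | CC(=O)OC[C@@]1(C)C[C@@H](O)C[C@@H](C)C1=C | intermediate
12 | alkoxy(triphenyl)phosphonium ion of 11 (not isolated) | CC(=O)OC[C@@]1(C)C[C@@H](O[P+](c2ccccc2)(c2ccccc2)c2ccccc2)C[C@@H](C)C1=C | intermediate
13 | [(1S,3R,5R)-5-(chloroacetoxy)-1,3-dimethyl-2-methylidenecyclohexyl]methyl acetate (ring-A component; C2 oxygen α, C19 β, H-10 α) | CC(=O)OC[C@@]1(C)C[C@H](OC(=O)CCl)C[C@@H](C)C1=C | intermediate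
14 | geraniol | CC(C)=CCC/C(C)=C/CO | starting material
15 | geranyl chloroacetate | CC(C)=CCC/C(C)=C/COC(=O)CCl | intermediate
16 | (2E,6E)-8-hydroxy-3,7-dimethylocta-2,6-dien-1-yl chloroacetate | OC/C(C)=C/CC/C(C)=C/COC(=O)CCl | intermediate
17 | (2E,6E)-8-(methanesulfonyloxy)-3,7-dimethylocta-2,6-dien-1-yl chloroacetate (not isolated) | CS(=O)(=O)OC/C(C)=C/CC/C(C)=C/COC(=O)CCl | intermediate
18 | (2E,6E)-8-chloro-3,7-dimethylocta-2,6-dien-1-yl chloroacetate | ClC/C(C)=C/CC/C(C)=C/COC(=O)CCl | intermediate
19 | (E)-2-methylallyl cation from 18 (not isolated) | [CH2+]/C(C)=C/CC/C(C)=C/COC(=O)CCl | intermediate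
20 | tertiary C5 cation after C6–C7 bond formation (not isolated) | CC(=O)OC[C@@]1(C)C[C@H](OC(=O)CCl)C[C@@H](C)[C+]1CC/C(C)=C/CC/C(C)=C/COC(=O)CCl | intermediate
21 | tertiary C10 cation after 1,2-hydride shift, H-5 α (not isolated) | CC(=O)OC[C@@]1(C)C[C@H](OC(=O)CCl)C[C+](C)[C@H]1CC/C(C)=C/CC/C(C)=C/COC(=O)CCl | intermediate
22 | bicyclic C8 cation after C9–C10 bond formation (not isolated) | CC(=O)OC[C@@]1(C)C[C@H](OC(=O)CCl)C[C@]2(C)[C@@H](CC/C(C)=C/COC(=O)CCl)[C+](C)CC[C@@H]12 | intermediate
23 | 19-acetoxylabda-7,13E-diene-2α,15-diyl bis(chloroacetate) | CC(=O)OC[C@@]1(C)C[C@H](OC(=O)CCl)C[C@]2(C)[C@@H](CC/C(C)=C/COC(=O)CCl)C(C)=CC[C@@H]12 | intermediate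
24 | 2α,15-dihydroxylabda-7,13E-dien-19-yl acetate (CNP0319060.1) | CC(=O)OC[C@@]1(C)C[C@H](O)C[C@]2(C)[C@@H](CC/C(C)=C/CO)C(C)=CC[C@@H]12 | target

## Summary and risks

Total step count: 14 (steps 1–9 ring A, steps 10–12 side-chain component, steps 13–14).
Longest linear sequence: 11 steps (steps 1–9, 13, 14).

Steps most likely to fail:

Step 13 (Proposed new method). What may go wrong: ionisation of 18 that is slow compared with acid-induced isomerisation or oligomerisation of the alkenes; interception of cation 20 by the neighbouring acetate; cis ring fusion; unselective terminal proton loss (C17 or C9 instead of C7) or chloride capture at C8. The fallback uses known chemistry: C6–C7 by cross-coupling, then a separate Brønsted-acid cyclisation. It sets out from ketone 9 and geraniol 14.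
- Ketone 9 is converted (KHMDS, PhNTf2, THF, −78 °C; only the C10 side can enolise) into the enol triflate F1.
- Geraniol 14 is silylated (TBDPSCl, imidazole) to geranyl tert-butyldiphenylsilyl ether F2.
- F2 is oxidised at the (E)-methyl group (SeO2, t-BuOOH) to the allylic alcohol F3 and further (MnO2) to the enal F4.
- Wittig methylenation (Ph3P=CH2) gives the triene F5.
- Hydroboration of the vinyl group of F5 with 9-BBN gives the B-alkyl borane F6 (not isolated).
- F6 is coupled in the same flask with F1 (Pd(dppf)Cl2, AsPh3, Cs2CO3, DMF/THF/H2O; B-alkyl Suzuki–Miyaura coupling) to the monocyclic triene F7, which holds the C5=C10 and (E)-C8=C9 double bonds.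
- Both silyl ethers are removed (TBAF, AcOH) to give the diol F8.
- A double Mitsunobu reaction with chloroacetic acid esterifies O-15 and inverts C2 to give the bis(chloroacetate) F9.
- F9 is treated with FSO3H in 2-nitropropane at −78 °C (protonation of C5=C10 at C5, chair cyclisation through C9, loss of H-7). This should give 23, where the route is rejoined. In this variant H-5 and C10 are set by the chair that keeps the C2 ester equatorial and the C19 arm axial.

Step 5. What may go wrong: palladation of the other geminal methyl group or of the C10 methyl group (through another chair or the other oxime geometry), or double acetoxylation. The fallback is an alkoxy-radical relay instead of a directing group on the ketone, with the site fixed by a 1,3-diaxial contact. It sets out from 2.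
- Hydroxyl-directed hydrogenation (Crabtree's catalyst, H2, CH2Cl2) adds hydrogen syn to the hydroxyl group and gives the trans hydroxy ketone F10. Its axial hydroxyl group is syn-axial to the methyl group that becomes C19.
- Nitrosation (NOCl, pyridine, −20 °C) gives the nitrite F11.
- Barton nitrite photolysis (hν > 300 nm, benzene, then warming in i-PrOH) should give the oxime F12 by 1,5-hydrogen transfer from that methyl group.
- Ti(III) cleavage of the oxime (aq. TiCl3, NH4OAc) gives the hydroxy aldehyde F13 (present as its lactol).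
- NaBH4 at −40 °C gives the diol F14.
- AcCl/2,4,6-collidine at −78 °C gives the primary acetate F15.
- DBU equilibrates the α-methyl centre to the all-equatorial acetate F16.
- Takai–Lombardo methylenation of F16 gives 11, where the route is rejoined.

Step 9. What may go wrong: elimination or retention instead of SN2 displacement, because the nucleophile must approach syn-axial to the C18 methyl group. The fallback is oxidation–reduction instead of displacement. It sets out from 11.
- Dess–Martin oxidation gives the ketone F17.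
- L-Selectride at −78 °C should attack from the equatorial side, because the axial approach is blocked by the syn-axial methyl group on the quaternary carbon in the chair that keeps the acetoxymethyl and ring methyl groups equatorial. This gives the inverted alcohol F18.
- Chloroacetyl chloride/pyridine gives 13, where the route is rejoined.

Further compounds
F1 | step 13 | [(1R,5S)-5-[(tert-butyldiphenylsilyl)oxy]-1,3-dimethyl-2-(trifluoromethanesulfonyloxy)cyclohex-2-en-1-yl]methyl acetate (enol triflate of 9) | CC(=O)OC[C@@]1(C)C[C@@H](O[Si](c2ccccc2)(c2ccccc2)C(C)(C)C)CC(C)=C1OS(=O)(=O)C(F)(F)F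
F2 | step 13 | geranyl tert-butyldiphenylsilyl ether | CC(C)=CCC/C(C)=C/CO[Si](c1ccccc1)(c1ccccc1)C(C)(C)C
F3 | step 13 | (2E,6E)-8-[(tert-butyldiphenylsilyl)oxy]-2,6-dimethylocta-2,6-dien-1-ol | OC/C(C)=C/CC/C(C)=C/CO[Si](c1ccccc1)(c1ccccc1)C(C)(C)C
F4 | step 13 | (2E,6E)-8-[(tert-butyldiphenylsilyl)oxy]-2,6-dimethylocta-2,6-dienal | O=C/C(C)=C/CC/C(C)=C/CO[Si](c1ccccc1)(c1ccccc1)C(C)(C)C
F5 | step 13 | tert-butyl{[(2E,6E)-3,7-dimethylnona-2,6,8-trien-1-yl]oxy}diphenylsilane | C=C/C(C)=C/CC/C(C)=C/CO[Si](c1ccccc1)(c1ccccc1)C(C)(C)C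
F6 | step 13 | B-[(3E,7E)-9-[(tert-butyldiphenylsilyl)oxy]-3,7-dimethylnona-3,7-dien-1-yl]-9-borabicyclo[3.3.1]nonane (not isolated) | C(C/C(C)=C/CC/C(C)=C/CO[Si](c1ccccc1)(c1ccccc1)C(C)(C)C)B1C2CCCC1CCC2
F7 | step 13 | monocyclic triene with C5=C10 and (E)-C8=C9, bis(silyl ether), C19 acetate | CC(=O)OC[C@@]1(C)C[C@@H](O[Si](c2ccccc2)(c2ccccc2)C(C)(C)C)CC(C)=C1CC/C(C)=C/CC/C(C)=C/CO[Si](c1ccccc1)(c1ccccc1)C(C)(C)C
F8 | step 13 | monocyclic triene diol (C2 hydroxyl β, C15 hydroxyl), C19 acetate | CC(=O)OC[C@@]1(C)C[C@@H](O)CC(C)=C1CC/C(C)=C/CC/C(C)=C/CO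
F9 | step 13 | monocyclic triene bis(chloroacetate) (C2 oxygen α), C19 acetate | CC(=O)OC[C@@]1(C)C[C@H](OC(=O)CCl)CC(C)=C1CC/C(C)=C/CC/C(C)=C/COC(=O)CCl
F10 | step 5 | (4S,6S)-4-hydroxy-2,2,6-trimethylcyclohexan-1-one | CC1(C)C[C@@H](O)C[C@H](C)C1=O
F11 | step 5 | (1S,5S)-3,3,5-trimethyl-4-oxocyclohexyl nitrite | CC1(C)C[C@@H](ON=O)C[C@H](C)C1=O
F12 | step 5 | (1R,3S,5S)-5-hydroxy-1,3-dimethyl-2-oxocyclohexane-1-carbaldehyde oxime | ON=C[C@@]1(C)C[C@@H](O)C[C@H](C)C1=O
F13 | step 5 | (1R,3S,5S)-5-hydroxy-1,3-dimethyl-2-oxocyclohexane-1-carbaldehyde (lactol form in solution) | O=C[C@@]1(C)C[C@@H](O)C[C@H](C)C1=O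
F14 | step 5 | (2R,4S,6S)-4-hydroxy-2-(hydroxymethyl)-2,6-dimethylcyclohexan-1-one | OC[C@@]1(C)C[C@@H](O)C[C@H](C)C1=O
F15 | step 5 | [(1R,3S,5S)-5-hydroxy-1,3-dimethyl-2-oxocyclohexyl]methyl acetate | CC(=O)OC[C@@]1(C)C[C@@H](O)C[C@H](C)C1=O
F16 | step 5 | [(1R,3R,5S)-5-hydroxy-1,3-dimethyl-2-oxocyclohexyl]methyl acetate | CC(=O)OC[C@@]1(C)C[C@@H](O)C[C@@H](C)C1=O
F17 | step 9 | [(1S,3R)-1,3-dimethyl-2-methylidene-5-oxocyclohexyl]methyl acetate | CC(=O)OC[C@@]1(C)CC(=O)C[C@@H](C)C1=C
F18 | step 9 | [(1S,3R,5R)-5-hydroxy-1,3-dimethyl-2-methylidenecyclohexyl]methyl acetate | CC(=O)OC[C@@]1(C)C[C@H](O)C[C@@H](C)C1=C
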